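The 1,3,5-trisubstituted benzene ring is traced back to a 5-alkylcyclohexane-1,3-dione, whose carbonyl carbons become the oxygen-bearing arene carbons C3 and C5 and whose C1 carries the (S)-2-hydroxytetradecyl chain. One operation builds this carbocycle: dimethyl malonate adds to the β-carbon of an acyclic (S,E)-6-benzyloxyoctadec-3-en-2-one (bond C1–C2) and the methyl ketone then closes onto a malonate ester (bond C3–C4). Because C3 and C5 are still ketone carbons at that stage, one is capped as a benzyl vinylogous ester before dehydrogenation, so the acetate later reaches a single oxygen. The stereocentre comes from an asymmetric allylboration and travels as a benzyl ether.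

Key step: step 4

Assumption: the ring stereocentres that appear in 12, 13, 14, 17, 19 and 20 form without control and are left unassigned, because decarboxylation and aromatisation remove them; only the side-chain carbinol centre is specified.

Remark on the precursor: the carbinol is carried as a benzyl ether, not a silyl ether. A benzyl ether tolerates the aqueous acid of the decarboxylation and the acid-catalysed enol etherification, benzyloxide is a poorer leaving group than a silanolate in the annulation, and the group leaves together with the aryl benzyl ether in the last step.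

Step 1
Reactants: 1 tridecanal; 2 allylmagnesium bromide; 3 (+)-B-methoxydiisopinocampheylborane (the enantiomer derived from (−)-α-pinene)
Product: 6 (S)-hexadec-1-en-4-ol, via (+)-B-allyldiisopinocampheylborane 4 (not isolated), via (4S)-hexadec-1-en-4-yl diisopinocampheylborinate 5 (not isolated)
Conditions: 3, 2, Et2O, −78 °C → rt, Mg salts filtered off; 1, Et2O, −100 °C; then NaOH aq, H2O2 (30% aq), rt → reflux
Reagents that add atoms: allylmagnesium bromide, C=CC[Mg]Br
Why: Brown asymmetric allylboration: the allyl group is transferred through a closed six-membered chair transition state in which the isopinocampheyl groups of the (−)-α-pinene-derived reagent expose the Re face of the aldehyde, which gives the (S)-carbinol with an unbranched alkyl chain, and the magnesium-free reagent at −100 °C is chosen because it should give the highest enantiomeric purity.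

Step 2
Reactants: 6 (S)-hexadec-1-en-4-ol; 7 benzyl bromide
Product: 8 (S)-4-(benzyloxy)hexadec-1-ene
Conditions: NaH, Bu4NI (cat.), THF/DMF, 0 °C → rt
Reagents that add atoms: benzyl bromide, BrCc1ccccc1
Why: Williamson etherification of the sodium alkoxide with benzyl bromide forms only an O–CH2 bond, so the carbinol configuration is retained, and the resulting ether is inert to the methoxide, hydroxide, aqueous acid and amide base used later and leaves in the final hydrogenolysis.

Step 3
Reactants: 8 (S)-4-(benzyloxy)hexadec-1-ene; 9 methyl vinyl ketone (but-3-en-2-one)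
Product: 10 (3E,6S)-6-(benzyloxy)octadec-3-en-2-one
Conditions: second-generation Hoveyda–Grubbs catalyst (3 mol %), 9 (3 equiv), CH2Cl2, 40 °C
Reagents that add atoms: methyl vinyl ketone, C=CC(C)=O
Why: Olefin cross-metathesis of a terminal alkene with an electron-poor vinyl ketone, which hardly homodimerises, should give the cross product selectively as the thermodynamically preferred E-enone with loss of ethylene, and the ether and the stereocentre are spectators.

Step 4
Reactants: 10 (3E,6S)-6-(benzyloxy)octadec-3-en-2-one; 11 dimethyl malonate
Product: 13 methyl 6-[(2S)-2-(benzyloxy)tetradecyl]-2,4-dioxocyclohexane-1-carboxylate (ring stereocentres as a mixture), via Michael adduct 12 (not isolated)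
Conditions: 11 (1.3 equiv), NaOMe (1.15 equiv), MeOH, 0 °C; 10, 0 °C → rt, then reflux; cold 1 M HCl work-up
Reagents that add atoms: dimethyl malonate, COC(=O)CC(=O)OC
Why: Methoxide converts the malonate, kept in slight excess so that no free methoxide remains, into its sodium enolate, which adds in Michael fashion to the β-carbon of enone 10 and forms C1–C2; proton transfer then gives the methyl-ketone enolate of adduct 12, whose terminal carbon attacks one malonate ester carbonyl and expels methoxide, forming C3–C4. The closest known reaction type is the classical malonate–enone Michael–Claisen annulation used for dimedone and other 5-alkylcyclohexane-1,3-diones. The single ring closes in a 6-(enolendo)-exo-trig mode, and the sequence is pulled forward because 13 is deprotonated to a doubly stabilised enolate that does not revert. Two ring stereocentres arise, at the carbon bearing the side chain and at the ester-bearing carbon, but neither is controlled or needed: the ester-bearing carbon is enolised and both vanish on decarboxylation and aromatisation, while the (S)-carbinol centre carries no acidic proton and is untouched. The step needs conjugate addition to outrun γ-deprotonation of 10, which would lead to deconjugation or vinylogous loss of benzyl alcohol; this is secured by the soft, weakly basic malonate anion, by the poor leaving-group ability of benzyloxide, and by the fact that after the Michael addition the benzyloxy group is no longer in a vinylogous β-position to the carbonyl group.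

Step 5
Reactants: 13 methyl 6-[(2S)-2-(benzyloxy)tetradecyl]-2,4-dioxocyclohexane-1-carboxylate
Product: 15 5-[(2S)-2-(benzyloxy)tetradecyl]cyclohexane-1,3-dione, via keto acid 14 (not isolated)
Conditions: NaOH (2 M aq), reflux; then HCl aq to pH 1, 80 °C
Reagents that add atoms: none
Why: Saponification of the methyl ester of the enolate-protected dione followed by acidification gives a β-keto acid that loses CO2 through the usual cyclic six-membered transition state on warming, while the benzyl ether tolerates hot aqueous base and dilute acid and the carbinol centre has no acidic proton.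

Step 6
Reactants: 15 5-[(2S)-2-(benzyloxy)tetradecyl]cyclohexane-1,3-dione; 16 benzyl alcohol
Product: 17 3-(benzyloxy)-5-[(2S)-2-(benzyloxy)tetradecyl]cyclohex-2-en-1-one (ring C5 as a mixture)
Conditions: 16 (1.5 equiv), TsOH·H2O (cat.), toluene, reflux, Dean–Stark
Reagents that add atoms: benzyl alcohol, OCc1ccccc1
Why: Acid-catalysed enol etherification of a cyclic 1,3-dione with an alcohol under azeotropic removal of water gives the vinylogous ester by O-functionalisation only, and because the two carbonyl groups of 15 are equivalent the choice of oxygen is immaterial apart from a ring epimer pair that converges in step 7.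

Step 7
Reactants: 17 3-(benzyloxy)-5-[(2S)-2-(benzyloxy)tetradecyl]cyclohex-2-en-1-one; 18 benzeneselenenyl bromide
Product: 22 3-(benzyloxy)-5-[(2S)-2-(benzyloxy)tetradecyl]phenol, via α′-selenide 19 (not isolated), via selenoxide 20 (not isolated), via dienone 21 (not isolated)
Conditions: LiN(iPr)2 (1.1 equiv), THF, −78 °C; 18, −78 °C; then H2O2 (30% aq), pyridine, CH2Cl2, 0 °C → rt
Reagents that add atoms: none
Why: Kinetic deprotonation of a 3-alkoxycyclohex-2-enone with a lithium amide takes place at the α′-carbon C6 (the regiochemistry of the Stork–Danheiser alkylation), the enolate is selenenylated there, and oxidation to the selenoxide is followed by syn-elimination toward the C5–H to a cross-conjugated dienone that tautomerises irreversibly to the phenol and thereby removes the ring stereocentres.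

Step 8
Reactants: 22 3-(benzyloxy)-5-[(2S)-2-(benzyloxy)tetradecyl]phenol; 23 acetic anhydride
Product: 24 3-(benzyloxy)-5-[(2S)-2-(benzyloxy)tetradecyl]phenyl acetate
Conditions: 23, pyridine, DMAP (cat.), CH2Cl2, 0 °C → rt
Reagents that add atoms: acetic anhydride, CC(=O)OC(C)=O
Why: Nucleophile-catalysed O-acylation of the only free hydroxyl group in 22 places the acetate on the intended phenolic oxygen without any statistical mixture, since the other phenol oxygen and the carbinol are benzyl ethers.

Step 9
Reactants: 24 3-(benzyloxy)-5-[(2S)-2-(benzyloxy)tetradecyl]phenyl acetate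
Product: 25 3-hydroxy-5-[(2S)-2-hydroxytetradecyl]phenyl acetate (target)
Conditions: H2 (1 atm), Pd/C (10%), EtOAc, rt
Reagents that add atoms: none
Why: Catalytic hydrogenolysis over palladium cleaves the benzylic C–O bonds of both the aryl and the secondary alkyl benzyl ether under neutral conditions in a non-nucleophilic solvent, in which the aryl acetate is neither reduced nor solvolysed and the homobenzylic carbinol C–O bond and its configuration are untouched.

Compound list
1 | tridecanal | CCCCCCCCCCCCC=O | starting material
2 | allylmagnesium bromide | C=CC[Mg]Br | starting material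
3 | (+)-B-methoxydiisopinocampheylborane | COB([C@H]1C[C@H]2C[C@H](C2(C)C)[C@@H]1C)[C@H]1C[C@H]2C[C@H](C2(C)C)[C@@H]1C | starting material
4 | (+)-B-allyldiisopinocampheylborane | C=CCB([C@H]1C[C@H]2C[C@H](C2(C)C)[C@@H]1C)[C@H]1C[C@H]2C[C@H](C2(C)C)[C@@H]1C | intermediate
5 | (4S)-hexadec-1-en-4-yl diisopinocampheylborinate | CCCCCCCCCCCC[C@H](OB([C@H]1C[C@H]2C[C@H](C2(C)C)[C@@H]1C)[C@H]1C[C@H]2C[C@H](C2(C)C)[C@@H]1C)CC=C | intermediate
6 | (S)-hexadec-1-en-4-ol | CCCCCCCCCCCC[C@H](O)CC=C | intermediate
7 | benzyl bromide | BrCc1ccccc1 | starting material
8 | (S)-4-(benzyloxy)hexadec-1-ene | CCCCCCCCCCCC[C@H](OCc1ccccc1)CC=C | intermediate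
9 | methyl vinyl ketone (but-3-en-2-one) | C=CC(C)=O | starting material
10 | (3E,6S)-6-(benzyloxy)octadec-3-en-2-one | CCCCCCCCCCCC[C@H](OCc1ccccc1)C/C=C/C(C)=O | intermediate
11 | dimethyl malonate | COC(=O)CC(=O)OC | starting material
12 | dimethyl 2-[(6S)-6-(benzyloxy)-2-oxooctadecan-4-yl]propanedioate (Michael adduct) | CCCCCCCCCCCC[C@H](OCc1ccccc1)CC(CC(C)=O)C(C(=O)OC)C(=O)OC | intermediate
13 | methyl 6-[(2S)-2-(benzyloxy)tetradecyl]-2,4-dioxocyclohexane-1-carboxylate | CCCCCCCCCCCC[C@H](OCc1ccccc1)CC1CC(=O)CC(=O)C1C(=O)OC | intermediate
14 | 6-[(2S)-2-(benzyloxy)tetradecyl]-2,4-dioxocyclohexane-1-carboxylic acid (keto acid) | CCCCCCCCCCCC[C@H](OCc1ccccc1)CC1CC(=O)CC(=O)C1C(=O)O | intermediate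
15 | 5-[(2S)-2-(benzyloxy)tetradecyl]cyclohexane-1,3-dione | CCCCCCCCCCCC[C@H](OCc1ccccc1)CC1CC(=O)CC(=O)C1 | intermediate
16 | benzyl alcohol | OCc1ccccc1 | starting material
17 | 3-(benzyloxy)-5-[(2S)-2-(benzyloxy)tetradecyl]cyclohex-2-en-1-one | CCCCCCCCCCCC[C@H](OCc1ccccc1)CC1CC(=O)C=C(OCc2ccccc2)C1 | intermediate
18 | benzeneselenenyl bromide | Br[Se]c1ccccc1 | starting material
19 | 3-(benzyloxy)-5-[(2S)-2-(benzyloxy)tetradecyl]-6-(phenylselanyl)cyclohex-2-en-1-one (α′-selenide) | CCCCCCCCCCCC[C@H](OCc1ccccc1)CC1CC(OCc2ccccc2)=CC(=O)C1[Se]c1ccccc1 | intermediate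
20 | 3-(benzyloxy)-5-[(2S)-2-(benzyloxy)tetradecyl]-6-(phenylseleninyl)cyclohex-2-en-1-one (selenoxide) | CCCCCCCCCCCC[C@H](OCc1ccccc1)CC1CC(OCc2ccccc2)=CC(=O)C1[Se](=O)c1ccccc1 | intermediate
21 | 3-(benzyloxy)-5-[(2S)-2-(benzyloxy)tetradecyl]cyclohexa-2,5-dien-1-one (dienone) | CCCCCCCCCCCC[C@H](OCc1ccccc1)CC1=CC(=O)C=C(OCc2ccccc2)C1 | intermediate
22 | 3-(benzyloxy)-5-[(2S)-2-(benzyloxy)tetradecyl]phenol | CCCCCCCCCCCC[C@H](OCc1ccccc1)Cc1cc(O)cc(OCc2ccccc2)c1 | intermediate
23 | acetic anhydride | CC(=O)OC(C)=O | starting material
24 | 3-(benzyloxy)-5-[(2S)-2-(benzyloxy)tetradecyl]phenyl acetate | CCCCCCCCCCCC[C@H](OCc1ccccc1)Cc1cc(OC(C)=O)cc(OCc2ccccc2)c1 | intermediate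
25 | 3-hydroxy-5-[(2S)-2-hydroxytetradecyl]phenyl acetate | CCCCCCCCCCCC[C@H](O)Cc1cc(O)cc(OC(C)=O)c1 | target

Total step count: 9
Longest linear sequence: 9 steps (1 → 25)

Steps most likely to fail

Step 4. The base may remove a γ-proton of 10 in place of conjugate addition, so that the double bond moves out of conjugation or benzyl alcohol is lost by vinylogous elimination; at reflux the Michael addition may also reverse before the ring closes. The fallback exchanges the roles of donor and acceptor, so that the acceptor is a far less acidic enoate. It sets out from 8: cross-metathesis with methyl acrylate (second-generation Hoveyda–Grubbs catalyst, CH2Cl2, 40 °C) should give methyl (2E,5S)-5-(benzyloxy)heptadec-2-enoate F1. Methyl acetoacetate and NaOMe in refluxing MeOH then add to F1 to give dimethyl 2-acetyl-3-[(2S)-2-(benzyloxy)tetradecyl]pentanedioate F2, which is not isolated and closes by Claisen condensation of the acetyl methyl group onto the chain ester. The product is the same keto ester, so the route is rejoined at 13.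

Step 7. Proton exchange between the enolate and the more acidic α-seleno ketone may cause double selenenylation and return 17, and the electron-rich phenol may be oxidised further by the peroxide and selenium by-products as it forms. The fallback is a palladium-mediated dehydrosilylation (Saegusa–Ito oxidation), which needs no peroxide. It sets out from 17: LiN(iPr)2 and Me3SiCl (THF, −78 °C) should give 1-(benzyloxy)-5-[(2S)-2-(benzyloxy)tetradecyl]-3-(trimethylsilyloxy)cyclohexa-1,3-diene F3. Pd(OAc)2 (divalent palladium) in MeCN at rt then gives dienone 21 by β-hydride elimination from the palladium enolate, and 21 tautomerises to 22, where the route is rejoined.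

Step 1. Incomplete facial selectivity in the allyl transfer, for example through residual magnesium salts or warming during the addition, would leave the minor enantiomer, and the route has no resolution step downstream. The fallback takes the stereocentre from a kinetically resolved terminal epoxide. It sets out from 1: Corey–Chaykovsky epoxidation (Me3S+ I−, NaH, DMSO/THF, 0 °C) should give racemic 2-dodecyloxirane F4. Hydrolytic kinetic resolution with a chiral (salen)Co(OAc) complex of trivalent cobalt (the catalyst enantiomer that hydrolyses the (R)-epoxide, 0.55 equiv H2O) leaves (S)-2-dodecyloxirane F5. Opening of F5 at its terminal carbon with vinylmagnesium bromide and CuI (cat.) in THF at −30 °C does not touch the stereocentre and rejoins the route at 6.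

Further compounds
F1 | step 4 | methyl (2E,5S)-5-(benzyloxy)heptadec-2-enoate | CCCCCCCCCCCC[C@H](OCc1ccccc1)C/C=C/C(=O)OC
F2 | step 4 | dimethyl 2-acetyl-3-[(2S)-2-(benzyloxy)tetradecyl]pentanedioate | CCCCCCCCCCCC[C@H](OCc1ccccc1)CC(CC(=O)OC)C(C(C)=O)C(=O)OC
F3 | step 7 | 1-(benzyloxy)-5-[(2S)-2-(benzyloxy)tetradecyl]-3-(trimethylsilyloxy)cyclohexa-1,3-diene | CCCCCCCCCCCC[C@H](OCc1ccccc1)CC1C=C(O[Si](C)(C)C)C=C(OCc2ccccc2)C1
F4 | step 1 | racemic 2-dodecyloxirane | CCCCCCCCCCCCC1CO1
F5 | step 1 | (S)-2-dodecyloxirane | CCCCCCCCCCCC[C@H]1CO1
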